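## Retrosynthetic overview

1. Target 9 ⇐ oxocene 8 by a late epoxidation of the ring Z-alkene C13=C14 (labdane numbering: C3 = CHBr, C8 = O-bearing ring carbon, C15 = OCH2).
2. 8 ⇐ (2Z,6E,10E)-geranylgeraniol 5 by one bromonium-triggered cascade: ring A, then ring B, then the eight-membered ether ring by capture of the C8 cation by the C15 hydroxyl.
3. 5 ⇐ ynol 3 by syn-carbomagnesiation, which sets the 13Z geometry that lets the hydroxyl reach C8.
4. 3 ⇐ (2E,6E)-farnesyl bromide 1, 1,3-dilithiopropyne and formaldehyde.

Assumption: the sense of induction of the chiral catalyst in step 3 is taken as written; if the first run gives ent-8, the enantiomeric catalyst is used.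

## Route

Step 1
Reactants: 1 (2E,6E)-farnesyl bromide
Product: 3 (6E,10E)-7,11,15-trimethylhexadeca-6,10,14-trien-2-yn-1-ol, via lithium acetylide 2 (not isolated)
Conditions: HC≡CCH2Br, n-BuLi (2 equiv), TMEDA, Et2O/hexane, −78 °C; add 1, −78 °C → rt; then (CH2O)n, rt; H2O
Reagents that add atoms: propargyl bromide (used as 1,3-dilithiopropyne), C#CCBr; paraformaldehyde (as formaldehyde), C=O
Why: The sp3 carbanion of 1,3-dilithiopropyne displaces the primary allylic bromide (SN2 alkylation, alkene geometry untouched), and the remaining lithium acetylide is then hydroxymethylated by formaldehyde in the same flask (acetylide addition to an aldehyde).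

Step 2
Reactants: 3 (6E,10E)-7,11,15-trimethylhexadeca-6,10,14-trien-2-yn-1-ol
Product: 5 (2Z,6E,10E)-geranylgeraniol, via alkenylmagnesium bromide 4 (not isolated)
Conditions: MeMgBr (5 equiv), Fe(acac)3 (15 mol %), THF, −78 → 0 °C; H2O
Reagents that add atoms: methylmagnesium bromide, C[Mg]Br
Why: Alkoxide-directed iron-catalysed syn-carbomagnesiation of a propargylic alcohol puts Me on the distal alkyne carbon and Mg on the proximal one on the same side, so protonation leaves the chain cis to CH2OH (2Z); the isolated trisubstituted alkenes do not react.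

Step 3
Reactants: 5 (2Z,6E,10E)-geranylgeraniol
Product: 8 (3S,5R,8R,9R,10S,13Z)-3-bromo-8,15-epoxylabd-13-ene, via bromonium ion 6 (not isolated), via C8 carbocation 7 (not isolated)
Conditions: DBDMH (1.1 equiv), (R)-3,3'-bis(2,4,6-triisopropylphenyl)-BINOL N-triflylthiophosphoramide (10 mol %), toluene/CH2Cl2, −78 °C, 0.01 M; aq. Na2S2O3
Reagents that add atoms: 1,3-dibromo-5,5-dimethylhydantoin (DBDMH), CC1(C)N(Br)C(=O)N(Br)C1=O
Why: Proposed new method: the chiral P=S Lewis base carries Br+ from DBDMH to one face of the terminal isopropylidene alkene, the most electron-rich and least hindered one (the C13=C14 alkene is deactivated by its allylic C–O bond), which sets 3S; antiperiplanar chair–chair additions across the two E alkenes then give the trans-decalin with equatorial 3β-Br, 5α-H, 9α-H and 10β-Me, and the C8 cation is taken on its α face (anti to the new C9–C10 bond) by the C15 hydroxyl, which the 13Z alkene holds within reach, closing the oxocene with 8α-O and 8β-Me; the case for O-capture is that an alcohol is a far better carbocation nucleophile than an oxygen-deactivated trisubstituted alkene, which has to offset the eight- versus six-membered ring penalty against carbocyclisation through C14 and against E1 loss; closest known reaction types are the thiophosphoramide/DBDMH-catalysed enantioselective bromonium polyene cyclisation of homogeranylarenes and hydroxyl- or carbonyl-terminated bromonium polyene cyclisations with achiral Br+ reagents.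

Step 4
Reactants: 8 (3S,5R,8R,9R,10S,13Z)-3-bromo-8,15-epoxylabd-13-ene
Product: 9 (3S,5R,8R,9R,10S,13R,14S)-3-bromo-8,15:13,14-diepoxylabdane (target)
Conditions: mCPBA (1.2 equiv), NaHCO3, CH2Cl2, 0 °C
Reagents that add atoms: 3-chloroperoxybenzoic acid (mCPBA), OOC(=O)c1cccc(Cl)c1
Why: Prilezhaev epoxidation of the only alkene; the axial β-methyls on C8 and C10 keep the O–C15 and C11–C12 bonds staggered away from them, which holds the ring alkene on the α side of the oxocene with its inner face covered by the ring, so the peracid should add to the open outer face and give the cis-fused (13R,14S)-epoxide, while the buffer protects the acid-labile epoxide.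

## Compound list

1 | (2E,6E)-farnesyl bromide, (2E,6E)-1-bromo-3,7,11-trimethyldodeca-2,6,10-triene | CC(C)=CCC/C(C)=C/CC/C(C)=C/CBr | starting material
2 | lithium acetylide of (5E,9E)-6,10,14-trimethylpentadeca-5,9,13-trien-1-yne | CC(C)=CCC/C(C)=C/CC/C(C)=C/CCC#C[Li] | intermediate
3 | (6E,10E)-7,11,15-trimethylhexadeca-6,10,14-trien-2-yn-1-ol | CC(C)=CCC/C(C)=C/CC/C(C)=C/CCC#CCO | intermediate
4 | C2-alkenylmagnesium bromide (Mg cis to the new C3 methyl), bromomagnesium alkoxide form | CC(C)=CCC/C(C)=C/CC/C(C)=C/CC/C(C)=C(/[Mg]Br)CO[Mg]Br | intermediate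
5 | (2Z,6E,10E)-geranylgeraniol, (2Z,6E,10E)-3,7,11,15-tetramethylhexadeca-2,6,10,14-tetraen-1-ol | CC(C)=CCC/C(C)=C/CC/C(C)=C/CC/C(C)=C\CO | intermediate
6 | (S)-bromonium ion on the terminal alkene of 5 | CC1(C)[Br+][C@H]1CC/C(C)=C/CC/C(C)=C/CC/C(C)=C\CO | intermediate
7 | bicyclic tertiary C8 carbocation (3β-bromo trans-decalin, 9β side chain with Z-allylic alcohol) | CC1(C)[C@@H](Br)CC[C@]2(C)[C@@H](CC/C(C)=C\CO)[C+](C)CC[C@@H]12 | intermediate
8 | (3S,5R,8R,9R,10S,13Z)-3-bromo-8,15-epoxylabd-13-ene (3β-Br, trans-decalin, 8α-O, Z-oxocene) | CC1(C)[C@@H](Br)CC[C@]2(C)[C@H]3CC/C(C)=C\CO[C@]3(C)CC[C@@H]12 | intermediate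
9 | (3S,5R,8R,9R,10S,13R,14S)-3-bromo-8,15:13,14-diepoxylabdane, CNP0311742.2 | CC1(C)[C@@H](Br)CC[C@]2(C)[C@H]3CC[C@@]4(C)O[C@H]4CO[C@]3(C)CC[C@@H]12 | target

## Step count and risks

Total steps: 4. Longest linear sequence: 4 (1 → 3 → 5 → 8 → 9).

Most likely to fail, in order:

Step 3. The hydroxyl capture runs through an eight-membered transition state and may lose to carbocyclisation by C14 (a third six-membered carbocycle) or to E1 loss giving Δ7 and Δ8(17) alkenes; the enantiomeric ratio is also untested for this terminating group. The fallback moves oxygen capture at C8 into a six-membered transition state with no competing π-nucleophile and closes the oxocene afterwards by metathesis. It sets out from 1 and comes back at 8. 1 is alkylated with ethyl sodioacetoacetate (NaOEt, EtOH) to the β-keto ester ethyl (4E,8E)-2-acetyl-5,9,13-trimethyltetradeca-4,8,12-trienoate F1. Saponification and decarboxylation (aq. NaOH, then H3O+, heat) give (5E,9E)-farnesylacetone F2. The same catalyst/DBDMH cyclisation, now terminated by the ketone oxygen, gives the bicyclic enol ether 3β-bromo-8α,13-epoxy-14,15-dinorlabd-12-ene F3. Wet oxalic acid in THF hydrolyses it to the ketol 3β-bromo-8α-hydroxy-14,15-dinorlabdan-13-one F4. Ph3P=CH2 (THF) gives the 1,1-disubstituted alkene 3β-bromo-15-norlabd-13-en-8α-ol F5. KH and allyl bromide (THF, 18-crown-6) give the tertiary allyl ether 8α-allyloxy-3β-bromo-15-norlabd-13-ene F6. Ring-closing metathesis with second-generation Grubbs catalyst, RuCl2(=CHPh)(H2IMes)(PCy3), in hot toluene closes the ring Z-alkene and delivers 8.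

Step 4. The face selectivity rests on a conformational argument for the oxocene and could be reversed or low. The fallback delivers oxygen to the face opposite to the one an electrophile prefers. It sets out from 8 and comes back at 9. NBS in THF/H2O puts Br+ on the face the peracid used and water anti at the tertiary C13, giving the bromohydrin (13R,14R)-3β,14-dibromo-8α,15-epoxylabdan-13-ol F7. K2CO3 in MeOH closes the epoxide by backside displacement at C14, which gives 9.

Step 2. The regiochemistry or syn-selectivity of the iron-catalysed methyl addition may be incomplete on this polyene. The fallback sets the Z alkene by syn-carbocupration of an ynoate. It sets out from 2 (generated as in step 1) and comes back at 5. Quenching 2 with ClCO2Me gives methyl (6E,10E)-7,11,15-trimethylhexadeca-6,10,14-trien-2-ynoate F8. Me2CuLi (THF, −78 °C, MeOH quench at −78 °C) gives methyl (2Z,6E,10E)-geranylgeranoate F9. i-Bu2AlH (CH2Cl2, −78 °C) reduces it to 5.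

Further compounds
F1 | step 3 | ethyl (4E,8E)-2-acetyl-5,9,13-trimethyltetradeca-4,8,12-trienoate | CC(C)=CCC/C(C)=C/CC/C(C)=C/CC(C(C)=O)C(=O)OCC
F2 | step 3 | (5E,9E)-farnesylacetone, (5E,9E)-6,10,14-trimethylpentadeca-5,9,13-trien-2-one | CC(C)=CCC/C(C)=C/CC/C(C)=C/CCC(C)=O
F3 | step 3 | 3β-bromo-8α,13-epoxy-14,15-dinorlabd-12-ene | CC1(C)[C@@H](Br)CC[C@]2(C)[C@H]3CC=C(C)O[C@]3(C)CC[C@@H]12
F4 | step 3 | 3β-bromo-8α-hydroxy-14,15-dinorlabdan-13-one | CC1(C)[C@@H](Br)CC[C@]2(C)[C@@H](CCC(C)=O)[C@](C)(O)CC[C@@H]12
F5 | step 3 | 3β-bromo-15-norlabd-13-en-8α-ol | CC1(C)[C@@H](Br)CC[C@]2(C)[C@@H](CCC(C)=C)[C@](C)(O)CC[C@@H]12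
F6 | step 3 | 8α-allyloxy-3β-bromo-15-norlabd-13-ene | CC1(C)[C@@H](Br)CC[C@]2(C)[C@@H](CCC(C)=C)[C@](C)(OCC=C)CC[C@@H]12
F7 | step 4 | (13R,14R)-3β,14-dibromo-8α,15-epoxylabdan-13-ol | CC1(C)[C@@H](Br)CC[C@]2(C)[C@H]3CC[C@@](C)(O)[C@H](Br)CO[C@]3(C)CC[C@@H]12
F8 | step 2 | methyl (6E,10E)-7,11,15-trimethylhexadeca-6,10,14-trien-2-ynoate | CC(C)=CCC/C(C)=C/CC/C(C)=C/CCC#CC(=O)OC
F9 | step 2 | methyl (2Z,6E,10E)-3,7,11,15-tetramethylhexadeca-2,6,10,14-tetraenoate | CC(C)=CCC/C(C)=C/CC/C(C)=C/CC/C(C)=C\C(=O)OC
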